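**Strategy.** The pyranone ring (O1, C2, C3, C4, C4a, C8a) is first built one carbon short, as the furan ring of a 3-silyloxybenzofuran in which the future C2 and C4 are bonded directly. C3, already carrying the chromenyl B-ring, is then inserted between them as an arylchlorocarbene carbon. The chlorocyclopropane opens electrocyclically across the old C2–C4 bond and loses silyl chloride to give the isoflavone. One operation joins both halves, enlarges the five-membered ring to six and places the aryl group, exploiting that C3 lies between the O1-bearing C2 and the carbonyl C4. The C3 stereocentre is set afterwards by asymmetric transfer hydrogenation (dynamic kinetic resolution) and reoxidation.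

Key step: step 7

Remark: the drawn stereocentre is C3 with R configuration; 1, 2 and 12 are taken as commercial, and diazirine 11 is kept cold in pentane and used without storage.

Step 1
Reactants: 1 2,4-dihydroxybenzaldehyde; 2 3-methylbut-2-enal
Product: 3 5-hydroxy-2,2-dimethyl-2H-chromene-6-carbaldehyde
Conditions: pyridine, 120 °C
Reagents that add atoms: none
Why: Aldol-type condensation of the enal at C3 of the resorcinol followed by oxa-6π electrocyclisation (chromene annulation) should close the pyran on the free 4-OH, because the 2-OH is held in the hydrogen bond to the aldehyde.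

Step 2
Reactants: 3 5-hydroxy-2,2-dimethyl-2H-chromene-6-carbaldehyde
Product: 4 5-methoxy-2,2-dimethyl-2H-chromene-6-carbaldehyde
Conditions: MeI, K2CO3, DMF, 40 °C
Reagents that add atoms: iodomethane, CI
Why: Williamson O-methylation of the only remaining phenol should give the methyl ether once gentle warming breaks the chelate.

Step 3
Reactants: 4 5-methoxy-2,2-dimethyl-2H-chromene-6-carbaldehyde
Product: 7 5-methoxy-2,2-dimethyl-2H-chromene-6-carbonitrile, via aldoxime 5 (not isolated), via O-acetyl aldoxime 6 (not isolated)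
Conditions: NH2OH·HCl, pyridine, 60 °C; then Ac2O, 100 °C
Reagents that add atoms: hydroxylamine hydrochloride, NO.Cl; acetic anhydride, CC(=O)OC(C)=O (its acetyl group is in intermediate 6 only)
Why: Oxime formation and elimination of acetic acid from the O-acetyl oxime (aldoxime dehydration) should give the nitrile under conditions the chromene tolerates.

Step 4
Reactants: 7 5-methoxy-2,2-dimethyl-2H-chromene-6-carbonitrile
Product: 9 5-methoxy-2,2-dimethyl-2H-chromene-6-carboximidamide hydrochloride, via lithium N,N'-bis(trimethylsilyl)amidinate 8 (not isolated)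
Conditions: LiHMDS, THF, 0 °C to rt; then HCl/dioxane, 0 °C
Reagents that add atoms: lithium bis(trimethylsilyl)amide, [Li+].C[Si](C)(C)[N-][Si](C)(C)C; hydrogen chloride, Cl
Why: Addition of the silylamide to the nitrile and acidic N-desilylation (amidine synthesis from a nitrile) should give the amidinium chloride.

Step 5
Reactants: 9 5-methoxy-2,2-dimethyl-2H-chromene-6-carboximidamide hydrochloride
Product: 11 3-chloro-3-(5-methoxy-2,2-dimethyl-2H-chromen-6-yl)-3H-diazirine, via N,N'-dichloroamidine 10 (not isolated)
Conditions: aq. NaOCl, LiCl, DMSO/pentane, 0 °C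
Reagents that add atoms: sodium hypochlorite, [Na+].[O-]Cl (source of the chlorine atoms of 10 and 11)
Why: Graham oxidation should give the chlorodiazirine by fast N-chlorination to the dichloroamidine and base-induced N–N closure with chloride ending on carbon, while the basic medium and immediate extraction into pentane protect the chromene double bond.

Step 6
Reactants: 12 4,6-dihydroxybenzofuran-3(2H)-one
Product: 13 3,4,6-tris(tert-butyldimethylsilyloxy)benzofuran
Conditions: TBSOTf (3.3 equiv), Et3N, CH2Cl2, 0 °C
Reagents that add atoms: tert-butyldimethylsilyl trifluoromethanesulfonate, CC(C)(C)[Si](C)(C)OS(=O)(=O)C(F)(F)F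
Why: Silylation of both phenols and O-silylation of the ketone (silyl enol ether formation) should occur in one pot because enolisation towards C2 aromatises the furan ring.

Step 7
Reactants: 13 3,4,6-tris(tert-butyldimethylsilyloxy)benzofuran; 11 3-chloro-3-(5-methoxy-2,2-dimethyl-2H-chromen-6-yl)-3H-diazirine
Product: 16 5,7-bis(tert-butyldimethylsilyloxy)-3-(5-methoxy-2,2-dimethyl-2H-chromen-6-yl)-4H-chromen-4-one, via chlorocyclopropane 14 (not isolated), via 4-silyloxybenzopyrylium chloride 15 (not isolated)
Conditions: Na2CO3, MeCN, 40 °C, 11 added slowly to 13 (2 equiv)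
Reagents that add atoms: none
Why: Thermolysis of 11 releases the singlet aryl(chloro)carbene, which adds in a concerted (2+1) cheletropic step to the C2=C3 enol ether bond of 13 to close the cyclopropane of 14; ionisation of the C–Cl bond, pushed by the ring oxygen and the 3-silyloxy group, is coupled to disrotatory 2π-electrocyclic opening of the bond shared by the two rings, so the furan becomes the six-membered pyrylium ring of 15 by bond cleavage, not by a new closure, and chloride then removes the silyl group from O4 to give chromone 16. The closest known reactions are the Ciamician–Dennstedt carbon-atom insertion of arylchlorocarbenes into indoles and pyrroles and the dihalocarbene ring enlargement of cyclic silyl enol ethers. The stereocentres of 14 are transient and 16 is achiral, so this step needs no stereocontrol. Regioselectivity of the enlargement is fixed by the mechanism, since the cyclopropyl cation can only open across the bond opposite the carbon that loses chloride, which is the old C2–C3 bond of the benzofuran. Chemoselectivity for the enol ether over the chromene double bond rests on the three oxygen donors that make C2 of 13 far more nucleophilic, and is supported by keeping 13 in excess.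

Step 8
Reactants: 16 5,7-bis(tert-butyldimethylsilyloxy)-3-(5-methoxy-2,2-dimethyl-2H-chromen-6-yl)-4H-chromen-4-one
Product: 18 (3R,4R)-5,7-bis(tert-butyldimethylsilyloxy)-3-(5-methoxy-2,2-dimethyl-2H-chromen-6-yl)chroman-4-ol, via racemic isoflavanone 17 (not isolated)
Conditions: RuCl[(R,R)-TsDPEN](p-cymene) (5 mol %), HCO2H/Et3N (5:2), EtOAc, 40 °C
Reagents that add atoms: none
Why: Ru–H conjugate reduction of the chromone gives the rapidly racemising ketone 17, and asymmetric transfer hydrogenation of its carbonyl under dynamic kinetic resolution should set C4 as R through the (R,R)-TsDPEN ligand and C3 as R through the cis preference of hydride delivery; the unactivated chromene double bond is not a substrate.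

Step 9
Reactants: 18 (3R,4R)-5,7-bis(tert-butyldimethylsilyloxy)-3-(5-methoxy-2,2-dimethyl-2H-chromen-6-yl)chroman-4-ol
Product: 19 (3R)-5,7-bis(tert-butyldimethylsilyloxy)-3-(5-methoxy-2,2-dimethyl-2H-chromen-6-yl)chroman-4-one
Conditions: Dess–Martin periodinane, NaHCO3, CH2Cl2, 0 °C
Reagents that add atoms: none
Why: Dess–Martin oxidation of the benzylic alcohol under buffered, non-basic conditions should return the ketone without enolising the C3 stereocentre.

Step 10
Reactants: 19 (3R)-5,7-bis(tert-butyldimethylsilyloxy)-3-(5-methoxy-2,2-dimethyl-2H-chromen-6-yl)chroman-4-one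
Product: 20 (3R)-5,7-dihydroxy-3-(5-methoxy-2,2-dimethyl-2H-chromen-6-yl)chroman-4-one
Conditions: HF·pyridine, THF, 0 °C
Reagents that add atoms: none
Why: Fluoride cleavage of the two aryl silyl ethers in a mildly acidic medium (desilylation) should free both phenols without the base-induced enolisation that would racemise C3, and leaves the chromene and the methyl ether intact.

**Compound list**

1 | 2,4-dihydroxybenzaldehyde | O=Cc1ccc(O)cc1O | starting material
2 | 3-methylbut-2-enal | CC(C)=CC=O | starting material
3 | 5-hydroxy-2,2-dimethyl-2H-chromene-6-carbaldehyde | CC1(C)C=Cc2c(O)c(C=O)ccc2O1 | intermediate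
4 | 5-methoxy-2,2-dimethyl-2H-chromene-6-carbaldehyde | CC1(C)C=Cc2c(OC)c(C=O)ccc2O1 | intermediate
5 | 5-methoxy-2,2-dimethyl-2H-chromene-6-carbaldehyde oxime (E/Z, not isolated) | CC1(C)C=Cc2c(OC)c(C=NO)ccc2O1 | intermediate
6 | 5-methoxy-2,2-dimethyl-2H-chromene-6-carbaldehyde O-acetyl oxime (not isolated) | CC1(C)C=Cc2c(OC)c(C=NOC(C)=O)ccc2O1 | intermediate
7 | 5-methoxy-2,2-dimethyl-2H-chromene-6-carbonitrile | CC1(C)C=Cc2c(OC)c(C#N)ccc2O1 | intermediate
8 | lithium N,N'-bis(trimethylsilyl)-5-methoxy-2,2-dimethyl-2H-chromene-6-carboximidamidate (not isolated) | C[Si](C)(C)N=C([N-][Si](C)(C)C)c1ccc2OC(C)(C)C=Cc2c1OC.[Li+] | intermediate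
9 | 5-methoxy-2,2-dimethyl-2H-chromene-6-carboximidamide hydrochloride | NC(=[NH2+])c1ccc2OC(C)(C)C=Cc2c1OC.[Cl-] | intermediate
10 | N,N'-dichloro-5-methoxy-2,2-dimethyl-2H-chromene-6-carboximidamide (not isolated) | ClNC(=NCl)c1ccc2OC(C)(C)C=Cc2c1OC | intermediate
11 | 3-chloro-3-(5-methoxy-2,2-dimethyl-2H-chromen-6-yl)-3H-diazirine | CC1(C)C=Cc2c(OC)c(C3(Cl)N=N3)ccc2O1 | intermediate
12 | 4,6-dihydroxybenzofuran-3(2H)-one | O=C1COc2cc(O)cc(O)c12 | starting material
13 | 3,4,6-tris(tert-butyldimethylsilyloxy)benzofuran | CC(C)(C)[Si](C)(C)Oc1cc(O[Si](C)(C)C(C)(C)C)c2c(O[Si](C)(C)C(C)(C)C)coc2c1 | intermediate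
14 | chlorocyclopropane adduct of the carbene across C2=C3 of 13 (racemic, both epimers at the chlorine-bearing carbon, not isolated) | CC(C)(C)[Si](C)(C)Oc1cc(O[Si](C)(C)C(C)(C)C)c2c(c1)OC1C(Cl)(c3ccc4OC(C)(C)C=Cc4c3OC)C21O[Si](C)(C)C(C)(C)C | intermediate
15 | 4,5,7-tris(tert-butyldimethylsilyloxy)-3-(5-methoxy-2,2-dimethyl-2H-chromen-6-yl)-1-benzopyrylium chloride (not isolated) | CC(C)(C)[Si](C)(C)Oc1cc(O[Si](C)(C)C(C)(C)C)c2c(O[Si](C)(C)C(C)(C)C)c(-c3ccc4OC(C)(C)C=Cc4c3OC)c[o+]c2c1.[Cl-] | intermediate
16 | 5,7-bis(tert-butyldimethylsilyloxy)-3-(5-methoxy-2,2-dimethyl-2H-chromen-6-yl)-4H-chromen-4-one | COc1c(C2=COc3cc(O[Si](C)(C)C(C)(C)C)cc(O[Si](C)(C)C(C)(C)C)c3C2=O)ccc2c1C=CC(C)(C)O2 | intermediate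
17 | racemic 5,7-bis(tert-butyldimethylsilyloxy)-3-(5-methoxy-2,2-dimethyl-2H-chromen-6-yl)chroman-4-one (not isolated) | COc1c(C2COc3cc(O[Si](C)(C)C(C)(C)C)cc(O[Si](C)(C)C(C)(C)C)c3C2=O)ccc2c1C=CC(C)(C)O2 | intermediate
18 | (3R,4R)-5,7-bis(tert-butyldimethylsilyloxy)-3-(5-methoxy-2,2-dimethyl-2H-chromen-6-yl)chroman-4-ol (cis) | COc1c([C@@H]2COc3cc(O[Si](C)(C)C(C)(C)C)cc(O[Si](C)(C)C(C)(C)C)c3[C@@H]2O)ccc2c1C=CC(C)(C)O2 | intermediate
19 | (3R)-5,7-bis(tert-butyldimethylsilyloxy)-3-(5-methoxy-2,2-dimethyl-2H-chromen-6-yl)chroman-4-one | COc1c([C@@H]2COc3cc(O[Si](C)(C)C(C)(C)C)cc(O[Si](C)(C)C(C)(C)C)c3C2=O)ccc2c1C=CC(C)(C)O2 | intermediate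
20 | (3R)-5,7-dihydroxy-3-(5-methoxy-2,2-dimethyl-2H-chromen-6-yl)chroman-4-one | COc1c([C@@H]2COc3cc(O)cc(O)c3C2=O)ccc2c1C=CC(C)(C)O2 | target

**Step count.** Total: 10 steps. Longest linear sequence: 9 steps (1, 2, 3, 4, 5, 7, 8, 9, 10).

**Steps most likely to fail**

Step 7. The carbene may be consumed by azine formation, by insertion into its own ortho-methoxy group or by cyclopropanation of the chromene double bond before it adds to 13. The fallback keeps the one-carbon ring enlargement but separates it from the aryl transfer. It sets out from 13 and from 4 and comes back at 16. Dibromocarbene (phenyl(tribromomethyl)mercury, benzene, 80 °C) should enlarge the furan ring of 13 in the same way, with loss of the silyl group as its bromide, to give 3-bromo-5,7-bis(tert-butyldimethylsilyloxy)-4H-chromen-4-one F1. Aldehyde 4 would be oxidised (NaClO2, NaH2PO4, 2-methylbut-2-ene) to 5-methoxy-2,2-dimethyl-2H-chromene-6-carboxylic acid F2. Palladium-catalysed decarbonylative borylation of F2 (Piv2O, B2pin2, Pd(OAc)2, dppb, dioxane, 160 °C) would give 2-(5-methoxy-2,2-dimethyl-2H-chromen-6-yl)-4,4,5,5-tetramethyl-1,3,2-dioxaborolane F3. Suzuki–Miyaura coupling of F1 with F3 (Pd2(dba)3, SPhos, anhydrous K3PO4, toluene, 90 °C) should then give 16.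

Step 5. Hypochlorite may chlorinate the electron-rich arene or the chromene double bond, and the donor-substituted chlorodiazirine may ionise and decompose before use. The fallback makes the same arylchlorocarbene by α-elimination instead. It sets out from 4 and comes back at 14. Oxalyl chloride with catalytic triphenylphosphine oxide (CHCl3, rt) should convert 4 into 6-(dichloromethyl)-5-methoxy-2,2-dimethyl-2H-chromene F4. Deprotonation of F4 with LiTMP at −78 °C in the presence of 13 should deliver the carbenoid to the enol ether and give chlorocyclopropane 14, which continues to 16 as in step 7.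

Step 8. The crowded ketone next to the 5-silyloxy group may be reduced too slowly, so that the reaction stops at the racemic ketone, or a silyl ether may be lost in the formate medium. The fallback sets the stereocentre by protonation instead of reduction. It sets out from 16 and comes back at 19, so that steps 8 and 9 are both replaced. Conjugate reduction of 16 with L-Selectride (THF, −78 °C) and trapping with TMSCl should give 5,7-bis(tert-butyldimethylsilyloxy)-3-(5-methoxy-2,2-dimethyl-2H-chromen-6-yl)-4-(trimethylsilyloxy)-2H-chromene F5. Catalytic enantioselective protonation of F5 (BINOL-derived N-triflyl thiophosphoramide of the antipode that gives 3R, 2,4,6-trimethylphenol, toluene, rt) should then give 19.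

**Further compounds**

F1 | step 7 | 3-bromo-5,7-bis(tert-butyldimethylsilyloxy)-4H-chromen-4-one | CC(C)(C)[Si](C)(C)Oc1cc(O[Si](C)(C)C(C)(C)C)c2C(=O)C(Br)=COc2c1
F2 | step 7 | 5-methoxy-2,2-dimethyl-2H-chromene-6-carboxylic acid | CC1(C)C=Cc2c(OC)c(C(O)=O)ccc2O1
F3 | step 7 | 2-(5-methoxy-2,2-dimethyl-2H-chromen-6-yl)-4,4,5,5-tetramethyl-1,3,2-dioxaborolane | CC1(C)C=Cc2c(OC)c(B3OC(C)(C)C(C)(C)O3)ccc2O1
F4 | step 5 | 6-(dichloromethyl)-5-methoxy-2,2-dimethyl-2H-chromene | CC1(C)C=Cc2c(OC)c(C(Cl)Cl)ccc2O1
F5 | step 8 | 5,7-bis(tert-butyldimethylsilyloxy)-3-(5-methoxy-2,2-dimethyl-2H-chromen-6-yl)-4-(trimethylsilyloxy)-2H-chromene | COc1c(C2=C(O[Si](C)(C)C)c3c(O[Si](C)(C)C(C)(C)C)cc(O[Si](C)(C)C(C)(C)C)cc3OC2)ccc2c1C=CC(C)(C)O2
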